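The route rests on cutting the O3–C5' bond of the 1,4-dioxane. The key step exploits the position of C5' (primed atoms: guaiane). This oxygen-bearing quaternary ring-fusion carbon lies two bonds from C3' in the five-membered ring, so a C3' ketone with a C4'=C5' double bond makes it a Michael acceptor site. In one operation the free C3 phenol of a C1' aryl ether adds to C5'. This closes the dioxane, completes the propellane and fixes C5' from the face already set at C1'. The precursor is a C1'-aryloxy hydroazulenone whose aryl group, a 4-bromo-3-methylcatechol unit, is ring A. Rings B to E are then grown from the bromide through an arene-terminated polyene cyclisation.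

Key step: step 16

Conventions and assumptions (remarks on the chemistry)
- Unprimed locants follow friedelane numbering of the nor-triterpene (rings A to E). Primed locants follow guaiane numbering.
- The sense of induction of the copper hydride catalyst in step 4 is assigned by analogy with β-methylcycloalkenones. If it proves opposite, the antipodal ligand is used.
- Compounds 23–25, 41–52 and F1–F3 are drawn as the C4' epimer with the methyl group syn to O3. The other epimer would carry its C3' oxygen on the opposite face as well and would converge in step 37.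
- The tertiary C1' alcohol is arylated while C3' is a protected carbinol. A γ-hydroxy enone would enolise or cleave by retro-aldol reaction under the base needed.
- Compounds 22 and 23 carry the same configuration as the target at C7' (R), C10' (R), C1' (S) and C5' (S, in 23).

Step 1
Reactants: 1 (R)-(−)-carvone
Product: 2 triethylsilyl enol ether of (R)-dihydrocarvone (tetrasubstituted enol double bond)
Conditions: Et3SiH, RhCl(PPh3)3 (0.5 mol %), toluene, 50 °C
Reagents that add atoms: triethylsilane, CC[SiH](CC)CC
Why: Rhodium-catalysed 1,4-hydrosilylation of the enone should give the tetrasubstituted silyl enol ether regiospecifically and leave the isopropenyl group and the C7' centre of carvone untouched.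

Step 2
Reactants: 2 triethylsilyl enol ether of (R)-dihydrocarvone
Product: 3 6-methyl-3-(prop-1-en-2-yl)-1-(triethylsilyloxy)bicyclo[4.1.0]heptane (cyclopropane diastereomers, both used)
Conditions: Et2Zn, CH2I2, CH2Cl2, 0 °C
Reagents that add atoms: diiodomethane, [I]C[I]
Why: Simmons–Smith cyclopropanation should select the electron-rich enol ether over the isopropenyl group, and the two new centres are lost in step 3, so their configuration is irrelevant.

Step 3
Reactants: 3 siloxycyclopropane
Product: 5 (R)-3-methyl-6-(prop-1-en-2-yl)cyclohept-2-en-1-one, via β-chloro ketone 4 (not isolated)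
Conditions: FeCl3, DMF, 0 °C to rt; then NaOAc, MeOH, reflux
Reagents that add atoms: none
Why: In this Saegusa-type oxidative ring expansion, one-electron oxidation opens the internal cyclopropane bond to the ring-enlarged tertiary radical, which is chlorinated, and acetate then removes HCl to give the conjugated cycloheptenone (C5'=O, C1'=C10').

Step 4
Reactants: 5 (R)-3-methyl-6-(prop-1-en-2-yl)cyclohept-2-en-1-one
Product: 7 (3R,6R)-2-(but-2-yn-1-yl)-3-methyl-6-(prop-1-en-2-yl)cycloheptan-1-one, via diphenylsilyl enol ether 6 (not isolated)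
Conditions: Cu(OAc)2 (3 mol %), (R)-DTBM-SEGPHOS, Ph2SiH2, toluene, 0 °C; then Bu4N[Ph3SiF2], 1-bromobut-2-yne, CH2Cl2, rt
Reagents that add atoms: 1-bromobut-2-yne, CC#CCBr
Why: Copper hydride-catalysed asymmetric conjugate reduction sets C10' (R) under ligand control, and fluoride release of the regiodefined enolate allows alkylation at C1' only (conjugate reduction–alkylation); the C1' centre, expected trans, is erased in step 6.

Step 5
Reactants: 7 butynyl cycloheptanone
Product: 9 (7'R,10'R)-guaia-4',11'-dien-3'-one (C1' epimers), via 1,4-diketone 8 (not isolated)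
Conditions: NaAuCl4 (2 mol %), MeOH–H2O, 50 °C; then KOH, reflux
Reagents that add atoms: water, O
Why: Carbonyl-assisted gold-catalysed alkyne hydration (5-exo attack of the C5' carbonyl oxygen) places the new ketone at C3', and intramolecular aldol condensation of the 1,4-diketone closes the 2-methylcyclopentenone as in jasmone-type syntheses, while C7' and C10' are not enolisable.

Step 6
Reactants: 9 guaia-4',11'-dien-3'-one
Product: 10 3'-(tert-butyldimethylsilyloxy)guaia-1'(5'),3',11'-triene (silyloxycyclopentadiene, used at once)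
Conditions: TBSOTf, Et3N, CH2Cl2, 0 to 40 °C; extraction into pentane
Reagents that add atoms: tert-butyldimethylsilyl triflate, CC(C)(C)[Si](C)(C)OS(=O)(=O)C(F)(F)F
Why: Soft enolisation gives silyloxycyclopentadienes that interconvert by [1,5]-hydrogen shifts and should settle on the fully substituted diene with CH2 at C2', while C10' lies outside the diene and keeps its configuration.

Step 7
Reactants: 10 silyloxycyclopentadiene
Product: 12 (1'S,7'R,10'R)-1'-hydroxyguaia-4',11'-dien-3'-one, via endoperoxide 11 (not isolated)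
Conditions: O2, tetraphenylporphyrin, hν, CH2Cl2, −78 °C; then PPh3, −78 °C to rt; aqueous work-up
Reagents that add atoms: dioxygen, O=O
Why: Singlet oxygen adds [4+2] across C1' and C3' of the cyclopentadiene far faster than it attacks the isopropenyl group and from the face anti to the adjacent C10' methyl, which sets C1'; O–O reduction and collapse of the silyl hemiketal then give the γ-hydroxy enone.

Step 8
Reactants: 12 γ-hydroxy enone
Product: 13 (1'S,3'-trans)-guaia-4',11'-diene-1',3'-diol (C3' hydroxyl trans to the C1' hydroxyl)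
Conditions: NaBH4, CeCl3·7H2O, MeOH, −78 to 0 °C
Reagents that add atoms: none
Why: Luche 1,2-reduction removes the enolisable, retro-aldol-prone β-hydroxy ketone array before any strong base is used; hydride is expected from the face of the C1' hydroxyl, away from C10', and the C3' centre is erased again in step 15.

Step 9
Reactants: 13 ene-diol
Product: 14 3'-O-TBS ether of 13 (tertiary C1' hydroxyl free)
Conditions: TBSCl, imidazole, DMF, 0 °C
Reagents that add atoms: tert-butyldimethylsilyl chloride, CC(C)(C)[Si](C)(C)Cl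
Why: Silylation distinguishes the secondary allylic from the tertiary hydroxyl on steric grounds, and the trans relation of the two oxygens blocks silyl migration in step 13.

Step 10
Reactants: 15 3-bromo-2-methylphenol
Product: 16 3-bromo-6-iodo-2-methylphenol
Conditions: I2, NaHCO3, THF–H2O, rt
Reagents that add atoms: iodine, [I][I]
Why: Electrophilic iodination of the phenoxide should go ortho to oxygen and para to bromine, because the position para to oxygen is flanked by the bromine atom.

Step 11
Reactants: 16 3-bromo-6-iodo-2-methylphenol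
Product: 17 (3-bromo-6-iodo-2-methylphenoxy)triisopropylsilane
Conditions: TIPSOTf, 2,6-lutidine, CH2Cl2, 0 °C to rt
Reagents that add atoms: triisopropylsilyl triflate, CC(C)[Si](C(C)C)(C(C)C)OS(=O)(=O)C(F)(F)F
Why: O-silylation gives an aryl silyl ether that withstands the acidic oxidation of step 12 and the alkoxide of step 13 and is removed by fluoride under neutral conditions.

Step 12
Reactants: 17 aryl iodide
Product: 19 [4-bromo-3-methyl-2-(triisopropylsilyloxy)phenyl](2,4,6-trimethoxyphenyl)iodonium tosylate, via hydroxy(tosyloxy)iodoarene 18 (not isolated)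
Conditions: mCPBA, TsOH·H2O, MeCN, 60 °C; then 1,3,5-trimethoxybenzene
Reagents that add atoms: 1,3,5-trimethoxybenzene, COc1cc(OC)cc(OC)c1; p-toluenesulfonic acid, Cc1ccc(cc1)S(=O)(=O)O
Why: Oxidation of the aryl iodide to the trivalent iodane and electrophilic substitution of trimethoxybenzene (one-pot diaryliodonium synthesis) give a salt whose very electron-rich trimethoxyphenyl group acts as a non-transferable dummy.

Step 13
Reactants: 14 tertiary alcohol; 19 diaryliodonium tosylate
Product: 20 C1' aryl ether (aryl = 4-bromo-3-methyl-2-TIPSO-phenyl) with 3'-OTBS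
Conditions: KN(SiMe3)2, toluene, 0 °C; then 19, rt
Reagents that add atoms: none
Why: Metal-free O-arylation of a tertiary alkoxide by ligand coupling at trivalent iodine is known for congested tert-alkyl aryl ethers; the less electron-rich, ortho-substituted aryl group is transferred, the C1'–O bond is not broken so C1' is retained, and no enolisable carbonyl group is present.

Step 14
Reactants: 20 bis-silyl ether
Product: 21 C1' (4-bromo-2-hydroxy-3-methylphenyl) ether of diol 13
Conditions: Bu4NF, AcOH, THF, 0 °C to rt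
Reagents that add atoms: none
Why: Buffered fluoride cleaves the aryl and the allylic silyl ether in one operation without touching the tertiary allylic aryl ether.

Step 15
Reactants: 21 phenol allylic alcohol
Product: 22 (1'S,7'R,10'R)-1'-(4-bromo-2-hydroxy-3-methylphenoxy)guaia-4',11'-dien-3'-one (key-step precursor)
Conditions: MnO2 (activated), CH2Cl2, rt
Reagents that add atoms: none
Why: Manganese dioxide oxidises the allylic alcohol chemoselectively in the presence of a guaiacol-type phenol and of isolated alkenes, which restores the C4'=C5'–C3'=O acceptor only now that no strong base is needed.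

Step 16
Reactants: 22 C1'-aryloxy hydroazulenone with free C3 phenol
Product: 24 propellane benzodioxane C3' alcohol (OH cis to the C4' methyl), via propellane ketone 23 (not isolated)
Conditions: DBU (0.2 equiv), THF, 0 °C until the composition is constant; then −78 °C, LiBH(s-Bu)3; H2O
Reagents that add atoms: none
Why: DBU generates a little C3 phenoxide, which adds to C5', the β-carbon of the enone, and the enolate is protonated at C4'; this is an intramolecular oxa-Michael addition of a phenol to a β,β-disubstituted enone, the chromanone-type closure. The dioxane closes 6-exo-trig. The short O2–C2–C3–O3 tether from C1' reaches only the face of C5' that already carries the C1' oxygen, so the cis propellane with (S)-C5' is the only possible adduct, and C4' equilibrates to the epimer with methyl syn to the smaller O3 substituent. Because the addition is reversible and either aryloxy group of 23 can leave by retro-Michael reaction, the mixture is frozen at −78 °C and reduced in the same flask; the bulky borohydride attacks the unhindered cyclopentanone but not the tetrasubstituted enone, so unreacted 22 is recovered and recycled. Hydride comes anti to the C4' methyl in either C4' epimer, so every adduct has the C3' oxygen cis to the methyl and anti to H4', which is the arrangement the anti elimination of step 37 needs.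

Step 17
Reactants: 24 C3' alcohol
Product: 25 3'-O-TBS ether of 24 (aryl bromide for ring annulation)
Conditions: TBSOTf, 2,6-lutidine, CH2Cl2, 0 °C
Reagents that add atoms: tert-butyldimethylsilyl triflate, CC(C)(C)[Si](C)(C)OS(=O)(=O)C(F)(F)F
Why: Silylation stores the future C3'=C4' alkene as a saturated silyl ether, so no ionisable allylic tertiary aryl ether is present during the Lewis acid and palladium steps.

Step 18
Reactants: 26 2,3-dimethylbuta-1,3-diene
Product: 27 (E)-1,4-dibromo-2,3-dimethylbut-2-ene
Conditions: Br2, CH2Cl2, −20 °C to rt; crystallisation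
Reagents that add atoms: bromine, BrBr
Why: 1,4-Addition of bromine to the diene gives the crystalline (E)-dibromide, which fixes the geometry of the future C13=C14 tetrasubstituted alkene.

Step 19
Reactants: 27 (E)-dibromide
Product: 28 (E)-1,6-bis(isopropoxydimethylsilyl)-3,4-dimethylhex-3-ene
Conditions: (i-PrO)Me2SiCH2MgCl (from the chloride and Mg), Li2CuCl4 (cat.), THF, 0 °C
Reagents that add atoms: (isopropoxydimethylsilyl)methylmagnesium chloride, CC(C)O[Si](C)(C)C[Mg]Cl
Why: Copper-catalysed SN2 coupling of the hydroxymethyl-anion equivalent with both allylic bromides adds C11 and C16, and SN2' attack is disfavoured because it would create a quaternary carbon.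

Step 20
Reactants: 28 bis-silane
Product: 29 (E)-3,4-dimethylhex-3-ene-1,6-diol
Conditions: H2O2, KF, KHCO3, THF–MeOH, rt
Reagents that add atoms: hydrogen peroxide, OO
Why: Tamao oxidation converts both C–Si bonds into C–OH without affecting the tetrasubstituted alkene.

Step 21
Reactants: 29 symmetrical diol
Product: 30 (E)-6-hydroxy-3,4-dimethylhex-3-en-1-yl tosylate
Conditions: TsCl, Ag2O, KI (cat.), CH2Cl2, rt
Reagents that add atoms: p-toluenesulfonyl chloride, Cc1ccc(cc1)S(=O)(=O)Cl
Why: Silver oxide-mediated monotosylation is an established way to desymmetrise symmetrical diols.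

Step 22
Reactants: 30 monotosylate
Product: 31 (E)-3,4-dimethyloct-3-en-7-yn-1-ol
Conditions: LiC≡CH·H2NCH2CH2NH2, DMSO, rt
Reagents that add atoms: lithium acetylide, [Li]C#C
Why: SN2 displacement of the primary tosylate by acetylide adds C9 and C8 and tolerates the free hydroxyl as its alkoxide.

Step 23
Reactants: 31 enynol
Product: 33 (3E,7E)-3,4,7-trimethylundeca-3,7,10-trien-1-ol, via alkenylalane 32 (not isolated)
Conditions: Me3Al, Cp2ZrCl2 (cat.), CH2Cl2, rt; then vinyl bromide, Pd(PPh3)4, ZnCl2, THF, rt
Reagents that add atoms: trimethylaluminium, C[Al](C)C; vinyl bromide, C=CBr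
Why: Negishi zirconium-catalysed syn-carboalumination places methyl (C25) on C9 and aluminium on C8, and stereoretentive palladium-catalysed coupling with vinyl bromide gives the (E)-trisubstituted C8=C9 alkene together with C7 and C6.

Step 24
Reactants: 33 trienol
Product: 34 (3E,7E)-11-iodo-4,8,9-trimethylundeca-1,3,7-triene
Conditions: I2, PPh3, imidazole, CH2Cl2, 0 °C
Reagents that add atoms: iodine, [I][I]
Why: Appel-type iodination turns the primary alcohol (C16) into the alkylating agent under neutral conditions.

Step 25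
Reactants: 35 (S)-valinol; 36 5-oxohexanoic acid
Product: 37 (3S,8aR)-3-isopropyl-8a-methylhexahydro-5H-oxazolo[3,2-a]pyridin-5-one
Conditions: toluene, reflux, water separator
Reagents that add atoms: none
Why: Cyclodehydration of the amino alcohol with the δ-keto acid gives the bicyclic lactam as the thermodynamically preferred diastereomer with angular methyl and isopropyl on the same face.

Step 26
Reactants: 37 bicyclic lactam
Product: 38 6-methyl derivative of 37 (C6 epimers)
Conditions: LiN(i-Pr)2, THF, −78 °C; MeI
Reagents that add atoms: iodomethane, C[I]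
Why: Lactam enolate methylation introduces C28, and the new centre is planarised again in step 27.

Step 27
Reactants: 38 methyl lactam; 34 trienyl iodide
Product: 39 6-methyl-6-trienyl lactam (trienyl chain anti to the angular methyl)
Conditions: LiN(i-Pr)2, THF, −78 °C; then 34, DMPU, −78 to 0 °C
Reagents that add atoms: none
Why: In the second alkylation of the valinol-derived bicyclic lactam enolate the electrophile enters from the face opposite to the angular methyl and the isopropyl group, which sets the quaternary carbon that becomes C17.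

Step 28
Reactants: 39 trienyl lactam; 25 aryl bromide
Product: 41 ring A–polyene–lactam coupling product (new C5–C6 bond), via B-alkyl-9-BBN 40 (not isolated)
Conditions: 39, 9-BBN (1.0 equiv), THF, 0 °C to rt; then aq K3PO4, 25, Pd(OAc)2, SPhos, THF–DMF, 60 °C
Reagents that add atoms: none
Why: 9-BBN hydroborates only the terminal vinyl group of the diene in a separate operation, so the isopropenyl group of 25 never meets free borane, and B-alkyl Suzuki–Miyaura coupling joins C6 to the ortho-methyl aryl bromide.

Step 29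
Reactants: 41 coupled lactam
Product: 44 polyene (S)-4-methyl-4-alkylcyclohex-2-enone (ring E), via carbinolamine 42 (not isolated), via keto aldehyde 43 (not isolated)
Conditions: NaAlH2(OCH2CH2OMe)2, toluene, −20 to 0 °C; then Bu4NH2PO4 (aq), EtOH, reflux
Reagents that add atoms: none
Why: Partial reduction of the lactam, mildly acidic hydrolysis of the N,O-ketal and intramolecular aldol condensation are the standard release of 4,4-disubstituted cyclohexenones from such lactams and leave C17, the silyl ether and all alkenes unchanged.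

Step 30
Reactants: 44 polyene enone
Product: 45 pentacyclic C20 ketone (rings B, C and D closed; 8α-H, 9β-Me, 13α-Me, 14β-Me, 18β-H)
Conditions: MeAlCl2 (3 equiv), CH2Cl2, −78 to −20 °C
Reagents that add atoms: none
Why: In this Lewis acid-initiated cation–olefin polycyclisation with Friedel–Crafts termination at C10 (para to O3), the equatorial C16 tether attacks C18 axially and anti to the C17 methyl (cis D/E), anti addition across the (E)-C13=C14 and (E)-C8=C9 alkenes through chair-like folds gives the trans-anti-trans array, and the Al–Me bond scavenges the released proton so that the isopropenyl group is not protonated.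

Step 31
Reactants: 45 C20 ketone
Product: 46 C20 enol triflate (mainly the 20,21-ene; the 19,20-ene converges in step 33)
Conditions: KN(SiMe3)2, THF, −78 °C; PhNTf2
Reagents that add atoms: N-phenylbis(trifluoromethanesulfonimide), O=S(=O)(N(c1ccccc1)S(=O)(=O)C(F)(F)F)C(F)(F)F
Why: Kinetic enolisation and O-triflation of the only carbonyl group give the alkenyl triflate.

Step 32
Reactants: 46 enol triflate
Product: 47 α,β-unsaturated C29 methyl ester
Conditions: Pd(PPh3)4 (5 mol %), CO (1 atm), MeOH, Et3N, DMF, 50 °C
Reagents that add atoms: carbon monoxide, [C-]#[O+]; methanol, CO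
Why: Palladium-catalysed methoxycarbonylation of the alkenyl triflate adds C29, and no aryl halide or allylic ether is left to compete for the zerovalent palladium.

Step 33
Reactants: 47 enoate
Product: 48 saturated C29 methyl ester (C20 epimers)
Conditions: Mg, MeOH, 0 °C to rt
Reagents that add atoms: none
Why: Magnesium in methanol reduces conjugated esters selectively and leaves isolated alkenes, aryl ethers and the silyl ether alone, and the C20 centre is planarised again in step 34.

Step 34
Reactants: 48 ester
Product: 49 20β-methyl-20α-methoxycarbonyl pentacycle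
Conditions: LiN(i-Pr)2, THF, −78 °C; MeI, DMPU, −78 to 0 °C
Reagents that add atoms: iodomethane, C[I]
Why: Methylation of the exocyclic ester enolate should occur from the convex β face of the cis-fused D/E system (equatorial attack, the α face being shielded by C13 and its methyl group), which sets C20.

Step 35
Reactants: 49 6,7-dihydro pentacycle
Product: 50 6,7-dehydro pentacycle (styrene-type C6=C7)
Conditions: DDQ (1.2 equiv), 1,4-dioxane, rt
Reagents that add atoms: none
Why: DDQ dehydrogenation removes hydride from the secondary benzylic C6, which is para to O2 and more reactive than the C23 methyl, loss of H7 follows, and the quaternary C9 blocks further aromatisation while C8 keeps its configuration.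

Step 36
Reactants: 50 silyl ether
Product: 51 C3' alcohol
Conditions: Bu4NF, THF, 40 °C
Reagents that add atoms: none
Why: Fluoride desilylation frees the secondary alcohol without affecting the hindered tertiary methyl ester.

Step 37
Reactants: 51 C3' alcohol
Product: 53 target CNP0287532.2, via mesylate 52 (not isolated)
Conditions: MsCl, Et3N, CH2Cl2, 0 °C; then DBU, toluene, 90 °C
Reagents that add atoms: none
Why: E2 elimination of the mesylate, which stands anti to H4' by virtue of step 16, should follow the Zaitsev sense known for cis-2-methylcyclopentyl sulfonates and give the trisubstituted C3'=C4' alkene under basic conditions that the allylic tertiary aryl ether tolerates.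

Compound list
1 | (R)-(−)-carvone | C=C(C)[C@@H]1CC=C(C)C(=O)C1 | starting material
2 | triethylsilyl enol ether of (R)-dihydrocarvone | C=C(C)[C@@H]1CCC(C)=C(O[Si](CC)(CC)CC)C1 | intermediate
3 | 6-methyl-3-(prop-1-en-2-yl)-1-(triethylsilyloxy)bicyclo[4.1.0]heptane | C=C(C)[C@@H]1CCC2(C)CC2(O[Si](CC)(CC)CC)C1 | intermediate
4 | 3-chloro-3-methyl-6-(prop-1-en-2-yl)cycloheptanone | C=C(C)[C@@H]1CCC(C)(Cl)CC(=O)C1 | intermediate
5 | (R)-3-methyl-6-(prop-1-en-2-yl)cyclohept-2-en-1-one | C=C(C)[C@@H]1CCC(C)=CC(=O)C1 | intermediate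
6 | diphenylsilyl enol ether of (3R,6R)-3-methyl-6-isopropenylcycloheptanone | C=C(C)[C@@H]1CC[C@@H](C)C=C(O[SiH](c2ccccc2)c2ccccc2)C1 | intermediate
7 | (3R,6R)-2-(but-2-yn-1-yl)-3-methyl-6-(prop-1-en-2-yl)cycloheptan-1-one | C=C(C)[C@@H]1CC[C@@H](C)C(CC#CC)C(=O)C1 | intermediate
8 | (3R,6R)-3-methyl-2-(2-oxobutyl)-6-(prop-1-en-2-yl)cycloheptan-1-one | C=C(C)[C@@H]1CC[C@@H](C)C(CC(=O)CC)C(=O)C1 | intermediate
9 | (7'R,10'R)-guaia-4',11'-dien-3'-one | C=C(C)[C@@H]1CC[C@@H](C)C2CC(=O)C(C)=C2C1 | intermediate
10 | 3'-(TBSO)guaia-1'(5'),3',11'-triene | C=C(C)[C@@H]1CC[C@@H](C)C2=C(C1)C(C)=C(O[Si](C)(C)C(C)(C)C)C2 | intermediate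
11 | 1',3'-epidioxy-3'-(TBSO)guaia-4',11'-diene (peroxide anti to the C10' methyl) | C=C(C)[C@@H]1CC[C@@H](C)[C@@]23C[C@](O[Si](C)(C)C(C)(C)C)(OO3)C(C)=C2C1 | intermediate
12 | (1'S,7'R,10'R)-1'-hydroxyguaia-4',11'-dien-3'-one | C=C(C)[C@@H]1CC[C@@H](C)[C@@]2(O)CC(=O)C(C)=C2C1 | intermediate
13 | guaia-4',11'-diene-1',3'-diol (hydroxyls trans) | C=C(C)[C@@H]1CC[C@@H](C)[C@@]2(O)C[C@@H](O)C(C)=C2C1 | intermediate
14 | 3'-O-TBS ether of 13 | C=C(C)[C@@H]1CC[C@@H](C)[C@@]2(O)C[C@@H](O[Si](C)(C)C(C)(C)C)C(C)=C2C1 | intermediate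
15 | 3-bromo-2-methylphenol | Cc1c(O)cccc1Br | starting material
16 | 3-bromo-6-iodo-2-methylphenol | Cc1c(O)c(I)ccc1Br | intermediate
17 | (3-bromo-6-iodo-2-methylphenoxy)triisopropylsilane | Cc1c(O[Si](C(C)C)(C(C)C)C(C)C)c(I)ccc1Br | intermediate
18 | hydroxy(tosyloxy)iodoarene from 17 | Cc1c(O[Si](C(C)C)(C(C)C)C(C)C)c(I(O)OS(=O)(=O)c2ccc(C)cc2)ccc1Br | intermediate
19 | aryl(2,4,6-trimethoxyphenyl)iodonium tosylate | Cc1c(O[Si](C(C)C)(C(C)C)C(C)C)c([I+]c2c(OC)cc(OC)cc2OC)ccc1Br.Cc1ccc(cc1)S(=O)(=O)[O-] | intermediate
20 | C1' aryl ether with aryl OTIPS and 3'-OTBS | C=C(C)[C@@H]1CC[C@@H](C)[C@@]2(Oc3ccc(Br)c(C)c3O[Si](C(C)C)(C(C)C)C(C)C)C[C@@H](O[Si](C)(C)C(C)(C)C)C(C)=C2C1 | intermediate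
21 | C1' aryl ether with free phenol and free C3' allylic alcohol | C=C(C)[C@@H]1CC[C@@H](C)[C@@]2(Oc3ccc(Br)c(C)c3O)C[C@@H](O)C(C)=C2C1 | intermediate
22 | C1'-aryloxy hydroazulenone with free phenol (key-step precursor) | C=C(C)[C@@H]1CC[C@@H](C)[C@@]2(Oc3c(O)c(C)c(Br)cc3)CC(=O)C(C)=C2C1 | intermediate
23 | propellane benzodioxane ketone (key-step product) | C=C(C)[C@@H]1CC[C@@H](C)[C@@]23CC(=O)[C@H](C)[C@]2(C1)Oc1c(C)c(Br)ccc1O3 | intermediate
24 | propellane benzodioxane C3' alcohol (OH cis to C4' methyl) | C=C(C)[C@@H]1CC[C@@H](C)[C@@]23C[C@H](O)[C@H](C)[C@]2(C1)Oc1c(C)c(Br)ccc1O3 | intermediate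
25 | 3'-O-TBS ether of 24 | C=C(C)[C@@H]1CC[C@@H](C)[C@@]23C[C@H](O[Si](C)(C)C(C)(C)C)[C@H](C)[C@]2(C1)Oc1c(C)c(Br)ccc1O3 | intermediate
26 | 2,3-dimethylbuta-1,3-diene | C=C(C)C(C)=C | starting material
27 | (E)-1,4-dibromo-2,3-dimethylbut-2-ene | BrC/C(C)=C(C)/CBr | intermediate
28 | (E)-1,6-bis(isopropoxydimethylsilyl)-3,4-dimethylhex-3-ene | CC(C)O[Si](C)(C)CC/C(C)=C(C)/CC[Si](C)(C)OC(C)C | intermediate
29 | (E)-3,4-dimethylhex-3-ene-1,6-diol | OCC/C(C)=C(C)/CCO | intermediate
30 | (E)-6-hydroxy-3,4-dimethylhex-3-en-1-yl tosylate | Cc1ccc(cc1)S(=O)(=O)OCC/C(C)=C(C)/CCO | intermediate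
31 | (E)-3,4-dimethyloct-3-en-7-yn-1-ol | C#CCC/C(C)=C(C)/CCO | intermediate
32 | (E)-alkenyldimethylalane (aluminium alkoxide form) | C[Al](C)/C=C(C)/CC/C(C)=C(C)/CCO[Al](C)C | intermediate
33 | (3E,7E)-3,4,7-trimethylundeca-3,7,10-trien-1-ol | C=C/C=C(C)/CC/C(C)=C(C)/CCO | intermediate
34 | (3E,7E)-11-iodo-4,8,9-trimethylundeca-1,3,7-triene | C=C/C=C(C)/CC/C(C)=C(C)/CCI | intermediate
35 | (S)-valinol | CC(C)[C@H](N)CO | starting material
36 | 5-oxohexanoic acid | CC(=O)CCCC(=O)O | starting material
37 | (3S,8aR)-3-isopropyl-8a-methylhexahydro-5H-oxazolo[3,2-a]pyridin-5-one | O=C1CCC[C@@]2(C)OC[C@H](C(C)C)N12 | intermediate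
38 | 6-methyl lactam (C6 epimers) | CC1CC[C@@]2(C)OC[C@H](C(C)C)N2C1=O | intermediate
39 | 6-methyl-6-trienyl lactam | C=C/C=C(C)/CC/C(C)=C(C)/CC[C@@]1(C)CC[C@@]2(C)OC[C@H](C(C)C)N2C1=O | intermediate
40 | B-alkyl-9-BBN from 39 (boron on C6) | C1CC2CCCC(C1)B2CC/C=C(C)/CC/C(C)=C(C)/CC[C@@]1(C)CC[C@@]2(C)OC[C@H](C(C)C)N2C1=O | intermediate
41 | ring A–polyene–lactam | C=C(C)[C@@H]1CC[C@@H](C)[C@@]23C[C@H](O[Si](C)(C)C(C)(C)C)[C@H](C)[C@]2(C1)Oc1c(C)c(CC/C=C(C)/CC/C(C)=C(C)/CC[C@@]4(C)CC[C@@]5(C)OC[C@H](C(C)C)N5C4=O)ccc1O3 | intermediate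
42 | carbinolamine from 41 | C=C(C)[C@@H]1CC[C@@H](C)[C@@]23C[C@H](O[Si](C)(C)C(C)(C)C)[C@H](C)[C@]2(C1)Oc1c(C)c(CC/C=C(C)/CC/C(C)=C(C)/CC[C@@]4(C)CC[C@@]5(C)OC[C@H](C(C)C)N5C4O)ccc1O3 | intermediate
43 | keto aldehyde (C18 aldehyde, C20 methyl ketone) | C=C(C)[C@@H]1CC[C@@H](C)[C@@]23C[C@H](O[Si](C)(C)C(C)(C)C)[C@H](C)[C@]2(C1)Oc1c(C)c(CC/C=C(C)/CC/C(C)=C(C)/CC[C@](C)(C=O)CCC(C)=O)ccc1O3 | intermediate
44 | polyene with ring E as 4-methyl-4-alkylcyclohex-2-enone | C=C(C)[C@@H]1CC[C@@H](C)[C@@]23C[C@H](O[Si](C)(C)C(C)(C)C)[C@H](C)[C@]2(C1)Oc1c(C)c(CC/C=C(C)/CC/C(C)=C(C)/CC[C@]4(C)C=CC(=O)CC4)ccc1O3 | intermediate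
45 | pentacyclic C20 ketone | C=C(C)[C@@H]1CC[C@@H](C)[C@@]23C[C@H](O[Si](C)(C)C(C)(C)C)[C@H](C)[C@]2(C1)Oc1c(cc2c(c1C)CC[C@H]1[C@@]2(C)CC[C@@]2(C)[C@@H]4CC(=O)CC[C@]4(C)CC[C@]12C)O3 | intermediate
46 | C20 enol triflate | C=C(C)[C@@H]1CC[C@@H](C)[C@@]23C[C@H](O[Si](C)(C)C(C)(C)C)[C@H](C)[C@]2(C1)Oc1c(cc2c(c1C)CC[C@H]1[C@@]2(C)CC[C@@]2(C)[C@@H]4CC(OS(=O)(=O)C(F)(F)F)=CC[C@]4(C)CC[C@]12C)O3 | intermediate
47 | α,β-unsaturated C29 methyl ester | C=C(C)[C@@H]1CC[C@@H](C)[C@@]23C[C@H](O[Si](C)(C)C(C)(C)C)[C@H](C)[C@]2(C1)Oc1c(cc2c(c1C)CC[C@H]1[C@@]2(C)CC[C@@]2(C)[C@@H]4CC(C(=O)OC)=CC[C@]4(C)CC[C@]12C)O3 | intermediate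
48 | saturated C29 methyl ester (C20 epimers) | C=C(C)[C@@H]1CC[C@@H](C)[C@@]23C[C@H](O[Si](C)(C)C(C)(C)C)[C@H](C)[C@]2(C1)Oc1c(cc2c(c1C)CC[C@H]1[C@@]2(C)CC[C@@]2(C)[C@@H]4CC(C(=O)OC)CC[C@]4(C)CC[C@]12C)O3 | intermediate
49 | 20β-methyl-20α-methoxycarbonyl pentacycle | C=C(C)[C@@H]1CC[C@@H](C)[C@@]23C[C@H](O[Si](C)(C)C(C)(C)C)[C@H](C)[C@]2(C1)Oc1c(cc2c(c1C)CC[C@H]1[C@@]2(C)CC[C@@]2(C)[C@@H]4C[C@](C)(C(=O)OC)CC[C@]4(C)CC[C@]12C)O3 | intermediate
50 | 6,7-dehydro pentacycle with 3'-OTBS | C=C(C)[C@@H]1CC[C@@H](C)[C@@]23C[C@H](O[Si](C)(C)C(C)(C)C)[C@H](C)[C@]2(C1)Oc1c(cc2c(c1C)C=C[C@H]1[C@@]2(C)CC[C@@]2(C)[C@@H]4C[C@](C)(C(=O)OC)CC[C@]4(C)CC[C@]12C)O3 | intermediate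
51 | 6,7-dehydro pentacycle with free C3' alcohol | C=C(C)[C@@H]1CC[C@@H](C)[C@@]23C[C@H](O)[C@H](C)[C@]2(C1)Oc1c(cc2c(c1C)C=C[C@H]1[C@@]2(C)CC[C@@]2(C)[C@@H]4C[C@](C)(C(=O)OC)CC[C@]4(C)CC[C@]12C)O3 | intermediate
52 | C3' mesylate of 51 | C=C(C)[C@@H]1CC[C@@H](C)[C@@]23C[C@H](OS(C)(=O)=O)[C@H](C)[C@]2(C1)Oc1c(cc2c(c1C)C=C[C@H]1[C@@]2(C)CC[C@@]2(C)[C@@H]4C[C@](C)(C(=O)OC)CC[C@]4(C)CC[C@]12C)O3 | intermediate
53 | CNP0287532.2 | C=C(C)[C@@H]1CC[C@@H](C)[C@@]23CC=C(C)[C@]2(C1)Oc1c(cc2c(c1C)C=C[C@H]1[C@@]2(C)CC[C@@]2(C)[C@@H]4C[C@](C)(C(=O)OC)CC[C@]4(C)CC[C@]12C)O3 | target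

Total step count: 37. Longest linear sequence: 24 steps (steps 1–9, 13–17 and 28–37).

Steps most likely to fail

1. Step 16. The closure may stall at an unfavourable equilibrium, because a tetrasubstituted enone is given up and two adjacent fully substituted carbons are formed. The adduct may also revert, or lose the C1' aryloxy group, before it is reduced. The fallback sets out from 22 and comes back at 24. Compound 22 is treated with triethylsilyl triflate and 2,6-lutidine in CH2Cl2 at −78 to 0 °C. The silylated phenol oxygen then attacks the silyl-activated enone (silyl-transfer, Mukaiyama-type oxa-Michael addition), and the adduct is stored as the closed triethylsilyl enol ether F1. Formation of the Si–O bond takes the adduct out of the equilibrium. F1 is purified, protodesilylated with buffered fluoride at −78 °C to 23, and reduced at once with LiBH(s-Bu)3 to 24.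

2. Step 30. The cascade may end early by proton loss after ring D or ring C. The chair preference in the ring D fold may erode control at C13, C14, C8 and C9. The Lewis acid may also ionise the tertiary aryl ethers. The fallback sets out from 44 and comes back at 45.
   - The enone is converted with 1,2-bis(trimethylsilyloxy)ethane and catalytic Me3SiOTf at −78 °C into the ethylene ketal F2. The double bond cannot migrate because C17 is quaternary.
   - Ionisation of the ketal (SnCl4, 2,6-di-tert-butylpyridine, CH2Cl2, −78 °C) gives an alkoxyallyl cation. This is a stronger initiator at lower temperature (acetal-initiated polyene cyclisation).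
   - The cascade then delivers the pentacyclic 2-hydroxyethyl enol ether F3, which oxalic acid on wet silica hydrolyses to 45.

3. Step 13. Ligand coupling at iodine may be too slow between a neopentyl-like tertiary alkoxide and an ortho-silyloxy aryl group. Base-induced aryne formation or transfer of the wrong aryl group could then take over. The fallback sets out from 14 and 17 and comes back at 20. It is a palladium-catalysed C–O cross-coupling of the tertiary alcohol with the aryl iodide itself (Pd(OAc)2, a bulky di-tert-butyl biaryl phosphine, NaOt-Bu, toluene, 60–80 °C). Oxidative addition occurs at the C–I bond well before the hindered C–Br bond, and reductive elimination forms the same ether without passing through an iodonium salt.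

Further compounds
F1 | step 16 | closed propellane benzodioxane triethylsilyl enol ether (C3'(OSiEt3)=C4') | C=C(C)[C@@H]1CC[C@@H](C)[C@@]23CC(O[Si](CC)(CC)CC)=C(C)[C@]2(C1)Oc1c(C)c(Br)ccc1O3
F2 | step 30 | ethylene ketal of 44 | C=C(C)[C@@H]1CC[C@@H](C)[C@@]23C[C@H](O[Si](C)(C)C(C)(C)C)[C@H](C)[C@]2(C1)Oc1c(C)c(CC/C=C(C)/CC/C(C)=C(C)/CC[C@]4(C)C=CC5(OCCO5)CC4)ccc1O3
F3 | step 30 | pentacyclic C20 2-hydroxyethyl enol ether (19,20-ene) | C=C(C)[C@@H]1CC[C@@H](C)[C@@]23C[C@H](O[Si](C)(C)C(C)(C)C)[C@H](C)[C@]2(C1)Oc1c(cc2c(c1C)CC[C@H]1[C@@]2(C)CC[C@@]2(C)[C@@H]4C=C(OCCO)CC[C@]4(C)CC[C@]12C)O3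
F0 | step 13 | none | none
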